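**Strategy.** The synthesis rests on cutting the ring-fusion bond C1–C5 (daucane numbering), which is shared by the cyclopentane and the cycloheptene. The key step is an amine-catalysed intramolecular Michael addition that closes the five-membered ring by bonding the enamine carbon C5 to the β,β-disubstituted enone carbon C1, setting the quaternary C1 and the C5 methine in one operation under control of C4. It exploits the 1,5-relationship of the oxygenated carbons C6 and C9 across C5, C1 and C10. The precursor is an acyclic formyl dienone assembled from (S)-terpinen-4-ol, which supplies C4 with its isopropyl carbinol, and 2-methylbut-1-en-3-yne; ring-closing metathesis later forms the seven-membered ring.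

Key step: step 5

Remark: (S)-terpinen-4-ol of high enantiomeric purity and 4-(methoxymethoxy)benzoic acid are taken as commercial; atoms are discussed in daucane numbering (C1 methyl-bearing ring-fusion carbon, C4 isopropyl carbinol, C5 ring-fusion CH, C6 aroyloxy carbon, C7=C8, C9 acetoxy carbon, C10 ring CH2), while compound names use systematic numbering.

Step 1
Reactants: 1 (S)-terpinen-4-ol
Product: 2 (4S)-4-(methoxymethoxy)-1-methyl-4-(propan-2-yl)cyclohex-1-ene
Conditions: MOMCl, iPr2NEt, NaI (cat.), CH2Cl2, 40 °C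
Reagents that add atoms: chloromethyl methyl ether, COCCl
Why: MOM protection of the tertiary hydroxyl by alkylation with the iodide-activated chloromethyl ether should give an ether that survives ozone, acetylide, gold and amine catalysis, later supplies the chelating oxygen for step 6 and blocks retro-aldol chemistry at C4; the stereocentre is not touched.

Step 2
Reactants: 2 (4S)-4-(methoxymethoxy)-1-methyl-4-(propan-2-yl)cyclohex-1-ene
Product: 5 (5S)-7,7-dimethoxy-5-(methoxymethoxy)-5-(propan-2-yl)heptan-2-one, via methoxy hydroperoxide aldehyde 3 (not isolated), via hydroperoxy acetal 4 (not isolated)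
Conditions: O3, CH2Cl2/MeOH, −78 °C; TsOH·H2O, 23 °C; NaHCO3, then Me2S
Reagents that add atoms: ozone, [O-][O+]=O; methanol, CO
Why: Criegee ozonolysis in methanol places the carbonyl oxide on the more substituted alkene carbon (future C1), so the aldehyde terminus (future C6) is captured as its dimethyl acetal under acid and reduction of the methoxy hydroperoxide with Me2S then frees the C1 methyl ketone (terminally differentiating ozonolysis); C4 keeps its configuration.

Step 3
Reactants: 5 (5S)-7,7-dimethoxy-5-(methoxymethoxy)-5-(propan-2-yl)heptan-2-one; 6 2-methylbut-1-en-3-yne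
Product: 8 (8S)-10,10-dimethoxy-8-(methoxymethoxy)-2,5-dimethyl-8-(propan-2-yl)dec-1-en-3-yn-5-ol (both C5 epimers), via lithium acetylide 7 (not isolated)
Conditions: 6, n-BuLi, THF, −78 °C; then 5, −78 → 0 °C; H2O
Reagents that add atoms: none
Why: Nucleophilic 1,2-addition of the lithium acetylide to the unhindered methyl ketone gives the tertiary propargylic alcohol; the new carbinol centre needs no control because it is destroyed in step 4.

Step 4
Reactants: 8 (8S)-10,10-dimethoxy-8-(methoxymethoxy)-2,5-dimethyl-8-(propan-2-yl)dec-1-en-3-yn-5-ol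
Product: 9 (4E,8S)-10,10-dimethoxy-8-(methoxymethoxy)-2,5-dimethyl-8-(propan-2-yl)deca-1,4-dien-3-one (4Z isomer also expected)
Conditions: Ph3PAuNTf2 (2 mol %), MeOH (1 equiv), toluene, 23–50 °C
Reagents that add atoms: none
Why: Gold-catalysed Meyer–Schuster rearrangement (formal 1,3-shift of the hydroxyl group along the alkyne followed by tautomerisation) should convert the tertiary propargylic alcohol into the cross-conjugated dienone with the carbonyl at C9 and the electrophilic β-carbon at C1; the alkene geometry is irrelevant because this double bond is consumed in step 5.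

Step 5
Reactants: 9 (4E,8S)-10,10-dimethoxy-8-(methoxymethoxy)-2,5-dimethyl-8-(propan-2-yl)deca-1,4-dien-3-one
Product: 12 (1R,2R,5R)-2-(methoxymethoxy)-5-methyl-5-(3-methyl-2-oxobut-3-en-1-yl)-2-(propan-2-yl)cyclopentane-1-carbaldehyde, via formyl dienone 10 (not isolated), via pyrrolidine enamine 11 (not isolated)
Conditions: PPTS, acetone/H2O, 50 °C; then pyrrolidine (0.3 equiv), PhCO2H (0.3 equiv), CHCl3, 40 °C
Reagents that add atoms: water, O
Why: Acid hydrolysis of the dimethyl acetal unveils aldehyde 10; pyrrolidine condenses with it to the E-enamine 11, whose nucleophilic C5 adds to C1, the β-carbon of the trisubstituted enone, and hydrolysis of the resulting iminium ion releases 12 and the amine. The closest known reaction type is the secondary-amine-catalysed intramolecular Michael addition of aldehydes to enones, which gives trans-2-(2-oxoalkyl)cyclopentanecarbaldehydes. Only the cyclopentane closes, in the 5-exo-trig mode (enamine C=C and acceptor C=C both exocyclic to the new ring). C5 is controlled by C4: the C4–O bond takes the inside position and the bulkier isopropyl group stands anti to the forming bond, so the formyl group ends cis to the MOM-oxy group; C1 is controlled by C5 through the open transition state that keeps the C10 acceptor arm away from the enamine, so the arm ends trans and the methyl group cis to the formyl group. The step needs site selectivity for C1 over the unsubstituted terminus of the isopropenyl ketone, which the tether secures (C1 closes a five-membered ring, the other terminus would need a nine-membered one), and both geometric isomers of 9 converge because reversible amine addition equilibrates them. The MOM ether shuts off retro-aldol cleavage and β-elimination at C4.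

Step 6
Reactants: 12 (1R,2R,5R)-2-(methoxymethoxy)-5-methyl-5-(3-methyl-2-oxobut-3-en-1-yl)-2-(propan-2-yl)cyclopentane-1-carbaldehyde; 13 vinylmagnesium bromide
Product: 14 (1S)-1-[(1S,2R,5R)-2-(methoxymethoxy)-5-methyl-5-(3-methyl-2-oxobut-3-en-1-yl)-2-(propan-2-yl)cyclopentyl]prop-2-en-1-ol
Conditions: MgBr2·OEt2, CH2Cl2, −78 °C; then 13 (THF solution), −78 °C; aqueous work-up
Reagents that add atoms: none
Why: Chelation-controlled Grignard addition: MgBr2 bridges the aldehyde oxygen and the C4 MOM oxygen in a six-membered chelate, which activates the aldehyde over the cross-conjugated ketone and leaves open only the face flanked by H-5 (anti to the quaternary C1), so the vinyl group should add to give the (6S)-carbinol.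

Step 7
Reactants: 14 (1S)-1-[(1S,2R,5R)-2-(methoxymethoxy)-5-methyl-5-(3-methyl-2-oxobut-3-en-1-yl)-2-(propan-2-yl)cyclopentyl]prop-2-en-1-ol
Product: 15 (3R,3aS,4S,8aR)-4-hydroxy-3-(methoxymethoxy)-6,8a-dimethyl-3-(propan-2-yl)-2,3,3a,4,8,8a-hexahydroazulen-7(1H)-one
Conditions: second-generation Hoveyda–Grubbs catalyst (5 mol %), toluene, 80 °C
Reagents that add atoms: none
Why: Ring-closing olefin metathesis between the vinyl carbinol and the isopropenyl ketone closes the seven-membered ring and forms the trisubstituted C7=C8 bond with loss of ethylene, the ring size permitting only the cis alkene; no stereocentre is affected and the ring fusion is trans as set in step 5.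

Step 8
Reactants: 15 (3R,3aS,4S,8aR)-4-hydroxy-3-(methoxymethoxy)-6,8a-dimethyl-3-(propan-2-yl)-2,3,3a,4,8,8a-hexahydroazulen-7(1H)-one; 16 4-(methoxymethoxy)benzoic acid
Product: 18 (3R,3aS,4S,8aR)-3-(methoxymethoxy)-6,8a-dimethyl-7-oxo-3-(propan-2-yl)-1,2,3,3a,4,7,8,8a-octahydroazulen-4-yl 4-(methoxymethoxy)benzoate, via O-acylisourea 17 (not isolated)
Conditions: 16, DCC, DMAP, CH2Cl2, 23–40 °C
Reagents that add atoms: none
Why: Steglich esterification through the O-acylisourea and its acylpyridinium ion acylates the only free hydroxyl (the hindered secondary allylic C6–OH) with retention of configuration.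

Step 9
Reactants: 18 (3R,3aS,4S,8aR)-3-(methoxymethoxy)-6,8a-dimethyl-7-oxo-3-(propan-2-yl)-1,2,3,3a,4,7,8,8a-octahydroazulen-4-yl 4-(methoxymethoxy)benzoate
Product: 19 (3R,3aS,4S,7S,8aR)-7-hydroxy-3-(methoxymethoxy)-6,8a-dimethyl-3-(propan-2-yl)-1,2,3,3a,4,7,8,8a-octahydroazulen-4-yl 4-(methoxymethoxy)benzoate
Conditions: (R)-2-methyl-CBS-oxazaborolidine (0.5 equiv), catecholborane, toluene, −78 °C; aqueous work-up
Reagents that add atoms: none
Why: CBS reduction: the (R)-oxazaborolidine binds the enone carbonyl anti to the larger alkenyl flank (C8) and directs 1,2-hydride delivery from catecholborane to one face, which should give the (9S)-allylic alcohol (C7 in the systematic name) under reagent control without touching the esters.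

Step 10
Reactants: 19 (3R,3aS,4S,7S,8aR)-7-hydroxy-3-(methoxymethoxy)-6,8a-dimethyl-3-(propan-2-yl)-1,2,3,3a,4,7,8,8a-octahydroazulen-4-yl 4-(methoxymethoxy)benzoate
Product: 20 (3R,3aS,4S,7S,8aR)-7-(acetyloxy)-3-(methoxymethoxy)-6,8a-dimethyl-3-(propan-2-yl)-1,2,3,3a,4,7,8,8a-octahydroazulen-4-yl 4-(methoxymethoxy)benzoate
Conditions: Ac2O, Et3N, DMAP (cat.), CH2Cl2, 0 °C
Reagents that add atoms: acetic anhydride, CC(=O)OC(C)=O
Why: DMAP-catalysed acetylation of the only free hydroxyl (C9–OH) proceeds with retention of configuration.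

Step 11
Reactants: 20 (3R,3aS,4S,7S,8aR)-7-(acetyloxy)-3-(methoxymethoxy)-6,8a-dimethyl-3-(propan-2-yl)-1,2,3,3a,4,7,8,8a-octahydroazulen-4-yl 4-(methoxymethoxy)benzoate
Product: 21 (3R,3aS,4S,7S,8aR)-7-(acetyloxy)-3-hydroxy-6,8a-dimethyl-3-(propan-2-yl)-1,2,3,3a,4,7,8,8a-octahydroazulen-4-yl 4-hydroxybenzoate (CNP0305796.2)
Conditions: Me2BBr, CH2Cl2, −78 °C; then aq. NaHCO3
Reagents that add atoms: none
Why: Bromodimethylborane coordinates the acetal oxygens and bromide attacks the O–CH2–O carbon, so both MOM ethers (aryl and tertiary alkyl) are cleaved at low temperature without ionisation at C4 or at the allylic ester positions, and hydrolytic work-up should release the phenol and the tertiary alcohol of the target.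

**Compound list**

1 | (S)-terpinen-4-ol, (1S)-4-methyl-1-(propan-2-yl)cyclohex-3-en-1-ol | CC1=CC[C@](O)(C(C)C)CC1 | starting material
2 | (4S)-4-(methoxymethoxy)-1-methyl-4-(propan-2-yl)cyclohex-1-ene | CC1=CC[C@](OCOC)(C(C)C)CC1 | intermediate
3 | (3S)-6-hydroperoxy-6-methoxy-3-(methoxymethoxy)-3-(propan-2-yl)heptanal (C6 epimers) | CC(OC)(OO)CC[C@@](OCOC)(C(C)C)CC=O | intermediate
4 | (5S)-2-hydroperoxy-2,7,7-trimethoxy-5-(methoxymethoxy)-5-(propan-2-yl)heptane (C2 epimers) | CC(OC)(OO)CC[C@@](OCOC)(C(C)C)CC(OC)OC | intermediate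
5 | (5S)-7,7-dimethoxy-5-(methoxymethoxy)-5-(propan-2-yl)heptan-2-one | CC(=O)CC[C@@](OCOC)(C(C)C)CC(OC)OC | intermediate
6 | 2-methylbut-1-en-3-yne | C=C(C)C#C | starting material
7 | lithium 3-methylbut-3-en-1-yn-1-ide | [Li]C#CC(C)=C | intermediate
8 | (8S)-10,10-dimethoxy-8-(methoxymethoxy)-2,5-dimethyl-8-(propan-2-yl)dec-1-en-3-yn-5-ol (C5 epimers) | C=C(C)C#CC(C)(O)CC[C@@](OCOC)(C(C)C)CC(OC)OC | intermediate
9 | (4E,8S)-10,10-dimethoxy-8-(methoxymethoxy)-2,5-dimethyl-8-(propan-2-yl)deca-1,4-dien-3-one (E isomer drawn) | C=C(C)C(=O)/C=C(\C)CC[C@@](OCOC)(C(C)C)CC(OC)OC | intermediate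
10 | (3S,6E)-3-(methoxymethoxy)-6,9-dimethyl-8-oxo-3-(propan-2-yl)deca-6,9-dienal | C=C(C)C(=O)/C=C(\C)CC[C@@](OCOC)(C(C)C)CC=O | intermediate
11 | (4E,8R,9E)-8-(methoxymethoxy)-2,5-dimethyl-8-(propan-2-yl)-10-(pyrrolidin-1-yl)deca-1,4,9-trien-3-one (pyrrolidine enamine of 10) | C=C(C)C(=O)/C=C(\C)CC[C@@](OCOC)(C(C)C)/C=C/N1CCCC1 | intermediate
12 | (1R,2R,5R)-2-(methoxymethoxy)-5-methyl-5-(3-methyl-2-oxobut-3-en-1-yl)-2-(propan-2-yl)cyclopentane-1-carbaldehyde (CHO cis to OMOM and to the ring methyl) | C=C(C)C(=O)C[C@@]1(C)CC[C@@](OCOC)(C(C)C)[C@@H]1C=O | intermediate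
13 | vinylmagnesium bromide | C=C[Mg]Br | starting material
14 | (1S)-1-[(1S,2R,5R)-2-(methoxymethoxy)-5-methyl-5-(3-methyl-2-oxobut-3-en-1-yl)-2-(propan-2-yl)cyclopentyl]prop-2-en-1-ol | C=C(C)C(=O)C[C@@]1(C)CC[C@@](OCOC)(C(C)C)[C@@H]1[C@@H](O)C=C | intermediate
15 | (3R,3aS,4S,8aR)-4-hydroxy-3-(methoxymethoxy)-6,8a-dimethyl-3-(propan-2-yl)-2,3,3a,4,8,8a-hexahydroazulen-7(1H)-one (trans-fused) | O=C1C[C@@]2(C)CC[C@@](OCOC)(C(C)C)[C@@H]2[C@@H](O)C=C1C | intermediate
16 | 4-(methoxymethoxy)benzoic acid | COCOc1ccc(cc1)C(O)=O | starting material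
17 | N,N'-dicyclohexyl-O-[4-(methoxymethoxy)benzoyl]isourea | COCOc1ccc(cc1)C(=O)OC(=NC1CCCCC1)NC1CCCCC1 | intermediate
18 | (3R,3aS,4S,8aR)-3-(methoxymethoxy)-6,8a-dimethyl-7-oxo-3-(propan-2-yl)-1,2,3,3a,4,7,8,8a-octahydroazulen-4-yl 4-(methoxymethoxy)benzoate | O=C1C[C@@]2(C)CC[C@@](OCOC)(C(C)C)[C@@H]2[C@@H](OC(=O)c2ccc(OCOC)cc2)C=C1C | intermediate
19 | (3R,3aS,4S,7S,8aR)-7-hydroxy-3-(methoxymethoxy)-6,8a-dimethyl-3-(propan-2-yl)-1,2,3,3a,4,7,8,8a-octahydroazulen-4-yl 4-(methoxymethoxy)benzoate | O[C@H]1C[C@@]2(C)CC[C@@](OCOC)(C(C)C)[C@@H]2[C@@H](OC(=O)c2ccc(OCOC)cc2)C=C1C | intermediate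
20 | (3R,3aS,4S,7S,8aR)-7-(acetyloxy)-3-(methoxymethoxy)-6,8a-dimethyl-3-(propan-2-yl)-1,2,3,3a,4,7,8,8a-octahydroazulen-4-yl 4-(methoxymethoxy)benzoate | CC(=O)O[C@H]1C[C@@]2(C)CC[C@@](OCOC)(C(C)C)[C@@H]2[C@@H](OC(=O)c2ccc(OCOC)cc2)C=C1C | intermediate
21 | (3R,3aS,4S,7S,8aR)-7-(acetyloxy)-3-hydroxy-6,8a-dimethyl-3-(propan-2-yl)-1,2,3,3a,4,7,8,8a-octahydroazulen-4-yl 4-hydroxybenzoate (9α-acetoxy-4β-hydroxydauc-7-en-6α-yl 4-hydroxybenzoate) | CC(=O)O[C@H]1C[C@@]2(C)CC[C@@](O)(C(C)C)[C@@H]2[C@@H](OC(=O)c2ccc(O)cc2)C=C1C | target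

**Total step count:** 11. **Longest linear sequence:** 11 steps (from 1).

**Steps most likely to fail**

1. Step 5 (key step). Risk: slow carbon–carbon bond formation at the β,β-disubstituted acceptor carbon, which would let oligomerisation through the unsubstituted enone terminus compete, or poor facial selectivity at C1. Fallback: aldehyde 10 would be isolated after the acetal hydrolysis and converted with TBSOTf and Et3N (CH2Cl2, −78 °C) into the (4E,8R,9Z)-silyl enol ether F1. F1 would then be cyclised in a Mukaiyama–Michael reaction promoted by Me2AlCl (CH2Cl2, −78 °C), in which the Lewis-acid-activated dienone is attacked by the preformed neutral nucleophile; aqueous work-up would return keto aldehyde 12.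

2. Step 9. Risk: substrate control (hydride attack anti to the angular methyl group) overriding the catalyst, which would mean poor facial selectivity at C9. Fallback: from 18, Luche reduction (NaBH4, CeCl3·7H2O, MeOH, −78 °C) would be used deliberately under substrate control to give the (7R)-alcohol F3 (the C9 epimer in daucane numbering). Mitsunobu esterification of F3 with acetic acid (PPh3, DIAD, THF) would install the acetate with inversion, rejoining the route directly at 20.

3. Step 4. Risk: dehydration of the tertiary propargylic alcohol (Rupe-type pathway) or decomposition of the cross-conjugated dienone under π-acid catalysis. Fallback: from ketone 5, Horner–Wadsworth–Emmons olefination with diethyl [2-(methoxy(methyl)amino)-2-oxoethyl]phosphonate (NaH, THF, 60 °C) would give the unsaturated Weinreb amide F2. Addition of isopropenylmagnesium bromide (THF, 0 °C) to F2 would deliver dienone 9.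

**Further compounds**

F1 | step 5 | (4E,8R,9Z)-10-[(tert-butyldimethylsilyl)oxy]-8-(methoxymethoxy)-2,5-dimethyl-8-(propan-2-yl)deca-1,4,9-trien-3-one | C=C(C)C(=O)/C=C(\C)CC[C@@](OCOC)(C(C)C)/C=C\O[Si](C)(C)C(C)(C)C
F2 | step 4 | (2E,6S)-N,8,8-trimethoxy-6-(methoxymethoxy)-N,3-dimethyl-6-(propan-2-yl)oct-2-enamide | CON(C)C(=O)/C=C(\C)CC[C@@](OCOC)(C(C)C)CC(OC)OC
F3 | step 9 | (3R,3aS,4S,7R,8aR)-7-hydroxy-3-(methoxymethoxy)-6,8a-dimethyl-3-(propan-2-yl)-1,2,3,3a,4,7,8,8a-octahydroazulen-4-yl 4-(methoxymethoxy)benzoate | O[C@@H]1C[C@@]2(C)CC[C@@](OCOC)(C(C)C)[C@@H]2[C@@H](OC(=O)c2ccc(OCOC)cc2)C=C1C
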